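The data were generated by integration for an exercise.

After 10.0 h the west run stops moving: its starting material falls 0.2 percentage points more by 12.0 h, less than the scatter of 0.5 points. I read that plateau as equilibrium. From it I decide what to charge next: ochre's partner, or twice that in green.

the same everywhere: starting material 0.10 M

| charge | partner | protic impurity | remark | time |
|---|---|---|---|---|
| west | 0.15 M | 0.0067 M | run made earlier |  |
| ochre | 0.150 M | 0.0100 M |  | 20 h |
| green | 0.300 M | 0.0100 M |  | 20 h |

- west (time / h: over-reaction product / %, starting material / %, target / %): 3.00: 0.4, 62.1, 31.4; 6.00: 0.5, 55.3, 37.9; 10.0: 0.3, 54.2, 39.1; 12.0: 0.3, 54.0, 38.9

(readings scatter by 0.5 percentage points)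

- which of these there is most of at the end, counted by the starting material in it, ochre (target / starting material / over-reaction product)
- which of these there is most of at the end, counted by the starting material in it, green (target / starting material / over-reaction product)
- how much there is at the end of the one of these that leads, in percent of the starting material charged: ochre
- how much there is at the end of the one of these that leads, in percent of the starting material charged: green

- on the list of suspects stand: starting material + partner <-> target + by-product; starting material + protic impurity -> quenched substrate; partner + target -> over-reaction product
- no earlier run changes the charge of protic impurity; that part of a forecast is a guess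

At its last reading the west run's balance is short by 6.80%, close to its protic impurity at 6.70% of the charge. So I subtract the impurity from the starting material one for one. No earlier run varies that charge, so this is a guess. I carry one number, the equilibrium constant K, the plateau quotient of products over reactants. I take c(by-product) equal to c(target):

K = c(target)·c(by-product) / (c(starting material)·c(partner)) = 0.252

Let a be the starting material left after the impurity, b the partner charged, x the target:

x·x = K·(a − x)·(b − x), with a = 0.0900 M

ochre: x = 0.0382 M, target 38.2%, starting material 51.8%

green: x = 0.0501 M, target 50.1%, starting material 39.9%

So I charge green and stop at 20 h. The forecast, slightly off my figures, names starting material at 51.7% for ochre and target at 49.8% for green. It holds that “impurity destroys starting material one-for-one and quickly”.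

The flask gives starting material at 51.0% in ochre and target at 48.1% in green.

    starting material + partner ⇌ target + by-product (K = 0.263, k = 1.26 L mol⁻¹ h⁻¹)
    starting material + protic impurity → quenched substrate (k = 24.7 L mol⁻¹ h⁻¹)
    partner + target → over-reaction product (k = 0.0149 L mol⁻¹ h⁻¹)

In ochre the quench has 98% of its turnover behind it at 2.00 h, and the reversible step has 87% of its own at 4.00 h. From 10.0 h to 20.0 h ochre's over-reaction product creeps from 0.534% to 1.16%. In green at 20.0 h the same quotient, taken from the amounts standing there, is 0.262, against K of 0.252. With the other charges and the time held, starting material and target end level at 0.224 M of partner, against green's 0.300 M. Left to 200 h, green holds target 30.9%, less than starting material at 31.9%.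

For the neighbour like ochre but with 0.60 M of partner, K gives x = 0.0618 M: target 61.8%, starting material 28.2%. The computed flask holds target 55.3%, starting material 25.8% and over-reaction product 8.97%.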